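The lower flavan's pyran ring (ring C) is closed by a formal [4+2] annulation. An aryl benzyl ether already holding O1–C2 is oxidised at C2 to the aryl oxocarbenium ion C4a=C8a–O1+=C2, a cationic 2-oxadiene that uses the free ortho carbon C4a of the phloroglucinol ring A. A two-carbon enediol bis(silyl ether) supplies C3–C4: Mukaiyama addition forms C2–C3, and Friedel–Crafts closure forms C4–C4a in the same operation. Loss of the extra C4 oxygen gives the flavan-3-one, whose dynamic kinetic transfer hydrogenation sets C2 and C3 together. Galloylation, bromine-capped 4β→6 coupling with activated epicatechin and hydrogenolysis complete the synthesis.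

Key step: step 6

Remark: the catalyst antipode in step 8 is chosen on the assumption that the substituted C2 flank of the ketone plays the role of the large, π-bearing group of an aryl ketone; the mirror-image complex would be used if a trial reduction showed the opposite sense.

Step 1
Reactants: 1 3,4,5-trihydroxybenzaldehyde
Product: 2 7-hydroxy-2,2-diphenyl-1,3-benzodioxole-5-carbaldehyde
Conditions: Ph2CCl2 (1.1 equiv), Ph2O, 175 °C
Reagents that add atoms: dichlorodiphenylmethane ClC(Cl)(c1ccccc1)c1ccccc1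
Why: Thermal ketalisation of a catechol with a gem-dichloride can only bridge two adjacent hydroxyls, so one phenol (the future 3'-oxygen) stays free and the other two carry a group that the final hydrogenolysis removes.

Step 2
Reactants: 2 7-hydroxy-2,2-diphenyl-1,3-benzodioxole-5-carbaldehyde; 3 3,4,5-tris(benzyloxy)benzoic acid
Product: 4 6-formyl-2,2-diphenyl-1,3-benzodioxol-4-yl 3,4,5-tris(benzyloxy)benzoate
Conditions: DCC, DMAP, CH2Cl2, rt
Reagents that add atoms: none
Why: Steglich esterification acylates the only free phenol and installs the protected 3'-O-galloyl group while the aldehyde is untouched.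

Step 3
Reactants: 4 6-formyl-2,2-diphenyl-1,3-benzodioxol-4-yl 3,4,5-tris(benzyloxy)benzoate
Product: 5 6-(hydroxymethyl)-2,2-diphenyl-1,3-benzodioxol-4-yl 3,4,5-tris(benzyloxy)benzoate
Conditions: NaBH4, THF/MeOH (10:1), −10 °C
Reagents that add atoms: none
Why: Chemoselective borohydride reduction, since the aldehyde should be reduced far faster than the hindered aryl benzoate at low temperature.

Step 4
Reactants: 5 6-(hydroxymethyl)-2,2-diphenyl-1,3-benzodioxol-4-yl 3,4,5-tris(benzyloxy)benzoate; 6 3,5-bis(benzyloxy)phenol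
Product: 7 6-{[3,5-bis(benzyloxy)phenoxy]methyl}-2,2-diphenyl-1,3-benzodioxol-4-yl 3,4,5-tris(benzyloxy)benzoate
Conditions: PPh3, DIAD, THF, 0 °C to rt
Reagents that add atoms: none
Why: Mitsunobu etherification alkylates the acidic phenol on oxygen under neutral conditions, which avoids C-alkylation of the phloroglucinol ring and makes the O1–C2 bond.

Step 5
Reactants: 8 (tert-butyldimethylsilyloxy)acetaldehyde
Product: 9 (Z)-1,2-bis(tert-butyldimethylsilyloxy)ethene
Conditions: TBSOTf, Et3N, CH2Cl2, 0 °C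
Reagents that add atoms: tert-butyldimethylsilyl triflate CC(C)(C)[Si](C)(C)OS(=O)(=O)C(F)(F)F
Why: Soft enolisation of the aldehyde with silyl triflate and amine gives a symmetric, nucleophilic two-carbon enol silane that carries the future C3 oxygen; its geometry is of no consequence.

Step 6
Reactants: 7 6-{[3,5-bis(benzyloxy)phenoxy]methyl}-2,2-diphenyl-1,3-benzodioxol-4-yl 3,4,5-tris(benzyloxy)benzoate; 9 (Z)-1,2-bis(tert-butyldimethylsilyloxy)ethene
Product: 11 racemic 5,7-bis(benzyloxy)-3,4-bis(tert-butyldimethylsilyloxy)flavan bearing the protected B ring (diastereomer mixture), via DDQH mixed acetal 10 (not isolated)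
Conditions: DDQ (1.0 equiv), 4 Å MS, CH2Cl2, 0 °C to rt; then 9 (1.5 equiv), TMSOTf (0.2 equiv), −78 °C; Et3N quench
Reagents that add atoms: none
Why: Proposed new method: DDQ abstracts hydride from the B-ring benzylic C2–H of 7 (cation stabilised by the para oxygen of the benzodioxole) and the ion pair collapses to the DDQH acetal 10, which TMSOTf re-ionises to the aryl oxocarbenium ion; enol silane 9 then adds through one carbon to C2 (Mukaiyama-type addition, C2–C3) and the resulting silyloxycarbenium ion at C4 is captured by the ortho carbon C4a of ring A (Friedel–Crafts, C4–C4a). The closest known reactions are the DDQ-mediated oxidative C–H coupling of benzylic ethers with enol-type nucleophiles through oxocarbenium ions (also run in two stages through a DDQH acetal) and the oxa-Povarov annulation of aryl oxocarbenium ions with alkenes. Ring C closes by 6-exo-trig attack of the arene on the C4=O+ carbon. C2, C3 and C4 arise without control as a diastereomer mixture, on purpose, because step 7 erases C3 and C4 and step 8 equilibrates C2. The step needs hydride loss at C2 only, which the electron-rich B ring should secure against the plain benzyl ethers; capture of the cation by 9 and not by ring A of a second molecule, which the more nucleophilic enol silane should secure; and a single regiochemistry, which the two equivalent ortho positions of ring A and the symmetric reagent guarantee.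

Step 7
Reactants: 11 racemic 5,7-bis(benzyloxy)-3,4-bis(tert-butyldimethylsilyloxy)flavan bearing the protected B ring
Product: 13 racemic flavan-3-one (5,7-bis(benzyloxy)-3-oxochroman bearing the protected B ring), via 3-silyloxy-2H-chromene 12 (not isolated)
Conditions: TMSOTf (1.2 equiv), i-Pr2NEt, CH2Cl2, −40 to 0 °C; then 1 M HCl, THF, 0 °C to rt, argon
Reagents that add atoms: none
Why: TMSOTf turns the benzylic C4 silyl ether into a leaving group, the 5,7-dialkoxy-stabilised C4 cation loses H3 to the amine (E1, as in the silyl triflate/amine conversion of acetals into enol ethers), and hydrolysis of the enol silane gives the ketone, removing the stereocentres C3 and C4.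

Step 8
Reactants: 13 racemic flavan-3-one
Product: 14 6-[(2R,3R)-5,7-bis(benzyloxy)-3-hydroxychroman-2-yl]-2,2-diphenyl-1,3-benzodioxol-4-yl 3,4,5-tris(benzyloxy)benzoate
Conditions: RuCl(p-cymene)[(R,R)-TsDPEN] (2 mol %), HCO2H/Et3N (5:2), CH2Cl2, 30 °C, argon
Reagents that add atoms: none
Why: Asymmetric transfer hydrogenation under dynamic kinetic resolution (Noyori type): Et3N should epimerise the acidic C2–H (α-keto, benzylic, α-oxy) faster than reduction, and the chiral Ru–H complex reduces one enantiomer from the face anti to the 2-aryl group, so catalyst control sets C3 (R) and the cis preference sets C2 (R) in one event.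

Step 9
Reactants: 14 (2R,3R)-alcohol
Product: 15 6-[(2R,3R)-5,7-bis(benzyloxy)-8-bromo-3-hydroxychroman-2-yl]-2,2-diphenyl-1,3-benzodioxol-4-yl 3,4,5-tris(benzyloxy)benzoate
Conditions: NBS (1.05 equiv), CH2Cl2, −40 °C to rt
Reagents that add atoms: N-bromosuccinimide O=C1CCC(=O)N1Br
Why: Electrophilic aromatic bromination goes to the most electron-rich ring (ring A) and there to the less hindered C8, as is usual for 5,7-di-O-benzyl flavan-3-ols; the bromine blocks C8 for the later coupling.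

Step 10
Reactants: 15 8-bromo (2R,3R)-alcohol; 3 3,4,5-tris(benzyloxy)benzoic acid
Product: 16 (2R,3R)-5,7-bis(benzyloxy)-8-bromo-2-{2,2-diphenyl-7-[3,4,5-tris(benzyloxy)benzoyloxy]-1,3-benzodioxol-5-yl}chroman-3-yl 3,4,5-tris(benzyloxy)benzoate
Conditions: DCC, DMAP, CH2Cl2, rt
Reagents that add atoms: none
Why: Steglich esterification of the axial 3-OH installs the second protected galloyl group without touching the configuration at C3.

Step 11
Reactants: 17 (−)-epicatechin
Product: 18 5,7,3',4'-tetra-O-benzyl-(−)-epicatechin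
Conditions: BnBr, K2CO3, DMF, 0 °C to rt
Reagents that add atoms: benzyl bromide BrCc1ccccc1
Why: Williamson benzylation of the four phenols, which are far more acidic than the 3-OH, under mild base leaves the secondary alcohol free and both bought stereocentres intact.

Step 12
Reactants: 18 5,7,3',4'-tetra-O-benzyl-(−)-epicatechin
Product: 19 8-bromo-5,7,3',4'-tetra-O-benzyl-(−)-epicatechin
Conditions: NBS (1.05 equiv), CH2Cl2, −40 °C to rt
Reagents that add atoms: N-bromosuccinimide O=C1CCC(=O)N1Br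
Why: Regioselective electrophilic bromination at C8 of ring A caps the most nucleophilic position of the future electrophile against self-condensation.

Step 13
Reactants: 19 8-bromo-5,7,3',4'-tetra-O-benzyl-(−)-epicatechin
Product: 20 8-bromo-5,7,3',4'-tetra-O-benzyl-4β-(2-ethoxyethoxy)-(−)-epicatechin
Conditions: DDQ, 2-ethoxyethanol, CH2Cl2, rt
Reagents that add atoms: 2-ethoxyethanol CCOCCO
Why: DDQ oxidises the C4 benzylic position to the ring-A-stabilised cation, which the alcohol traps from the face anti to the 3-OH and the 2-aryl group to give the 4β ether (3,4-trans).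

Step 14
Reactants: 20 8-bromo-5,7,3',4'-tetra-O-benzyl-4β-(2-ethoxyethoxy)-(−)-epicatechin; 16 bromine-capped bis(galloyl) lower unit
Product: 21 protected dimer, 8-bromo-5,7,3',4'-tetra-O-benzyl-epicatechin-(4β→6)-[8-bromo-5,7-di-O-benzyl-4',5'-O-diphenylmethylene-epigallocatechin 3,3'-bis-O-(3,4,5-tri-O-benzylgalloyl) ester]
Conditions: TMSOTf (0.2 equiv), 4 Å MS, CH2Cl2, −78 to −30 °C; 16 in excess (3 equiv, recovered)
Reagents that add atoms: none
Why: TMSOTf ionises the C4 ether to the ring-A-stabilised cation, which undergoes Friedel–Crafts attack by the only free ring-A position of 16 (C6, as C8 is bromine-capped); attack anti to the 3-OH and 2-aryl group of the epicatechin unit sets the 4β (3,4-trans) interflavan bond.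

Step 15
Reactants: 21 protected dimer
Product: 22 epicatechin-(4β→6)-epigallocatechin 3,3'-di-O-gallate (CNP0237700.1)
Conditions: H2 (1 atm), Pd(OH)2/C, THF/MeOH/H2O, rt
Reagents that add atoms: none
Why: Hydrogenolysis cleaves the twelve benzyl ethers and the diphenylmethylene ketal and reduces both aryl bromides, while the esters, the interflavan bond and the stereocentres are not affected.

Compound list
1 | 3,4,5-trihydroxybenzaldehyde | O=Cc1cc(O)c(O)c(O)c1 | starting material
2 | 7-hydroxy-2,2-diphenyl-1,3-benzodioxole-5-carbaldehyde | O=Cc1cc(O)c2OC(c3ccccc3)(c3ccccc3)Oc2c1 | intermediate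
3 | 3,4,5-tris(benzyloxy)benzoic acid | OC(=O)c1cc(OCc2ccccc2)c(OCc2ccccc2)c(OCc2ccccc2)c1 | starting material
4 | 6-formyl-2,2-diphenyl-1,3-benzodioxol-4-yl 3,4,5-tris(benzyloxy)benzoate | O=Cc1cc(OC(=O)c2cc(OCc3ccccc3)c(OCc3ccccc3)c(OCc3ccccc3)c2)c2OC(c3ccccc3)(c3ccccc3)Oc2c1 | intermediate
5 | 6-(hydroxymethyl)-2,2-diphenyl-1,3-benzodioxol-4-yl 3,4,5-tris(benzyloxy)benzoate | OCc1cc(OC(=O)c2cc(OCc3ccccc3)c(OCc3ccccc3)c(OCc3ccccc3)c2)c2OC(c3ccccc3)(c3ccccc3)Oc2c1 | intermediate
6 | 3,5-bis(benzyloxy)phenol | Oc1cc(OCc2ccccc2)cc(OCc2ccccc2)c1 | starting material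
7 | 6-{[3,5-bis(benzyloxy)phenoxy]methyl}-2,2-diphenyl-1,3-benzodioxol-4-yl 3,4,5-tris(benzyloxy)benzoate | O=C(Oc1cc(COc2cc(OCc3ccccc3)cc(OCc3ccccc3)c2)cc2OC(c3ccccc3)(c3ccccc3)Oc12)c1cc(OCc2ccccc2)c(OCc2ccccc2)c(OCc2ccccc2)c1 | intermediate
8 | (tert-butyldimethylsilyloxy)acetaldehyde | O=CCO[Si](C)(C)C(C)(C)C | starting material
9 | (Z)-1,2-bis(tert-butyldimethylsilyloxy)ethene | CC(C)(C)[Si](C)(C)O/C=C\O[Si](C)(C)C(C)(C)C | intermediate
10 | DDQH mixed acetal of 7 (C2 bears the 2,3-dichloro-5,6-dicyano-4-hydroxyphenoxy group; racemic) | O=C(Oc1cc(C(Oc2cc(OCc3ccccc3)cc(OCc3ccccc3)c2)Oc2c(Cl)c(Cl)c(O)c(C#N)c2C#N)cc2OC(c3ccccc3)(c3ccccc3)Oc12)c1cc(OCc2ccccc2)c(OCc2ccccc2)c(OCc2ccccc2)c1 | intermediate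
11 | 6-[5,7-bis(benzyloxy)-3,4-bis(tert-butyldimethylsilyloxy)chroman-2-yl]-2,2-diphenyl-1,3-benzodioxol-4-yl 3,4,5-tris(benzyloxy)benzoate (racemic, diastereomer mixture) | O=C(Oc1cc(C2Oc3cc(OCc4ccccc4)cc(OCc4ccccc4)c3C(O[Si](C)(C)C(C)(C)C)C2O[Si](C)(C)C(C)(C)C)cc2OC(c3ccccc3)(c3ccccc3)Oc12)c1cc(OCc2ccccc2)c(OCc2ccccc2)c(OCc2ccccc2)c1 | intermediate
12 | 6-[5,7-bis(benzyloxy)-3-(tert-butyldimethylsilyloxy)-2H-chromen-2-yl]-2,2-diphenyl-1,3-benzodioxol-4-yl 3,4,5-tris(benzyloxy)benzoate (racemic) | O=C(Oc1cc(C2Oc3cc(OCc4ccccc4)cc(OCc4ccccc4)c3C=C2O[Si](C)(C)C(C)(C)C)cc2OC(c3ccccc3)(c3ccccc3)Oc12)c1cc(OCc2ccccc2)c(OCc2ccccc2)c(OCc2ccccc2)c1 | intermediate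
13 | 6-[5,7-bis(benzyloxy)-3-oxochroman-2-yl]-2,2-diphenyl-1,3-benzodioxol-4-yl 3,4,5-tris(benzyloxy)benzoate (racemic flavan-3-one) | O=C(Oc1cc(C2Oc3cc(OCc4ccccc4)cc(OCc4ccccc4)c3CC2=O)cc2OC(c3ccccc3)(c3ccccc3)Oc12)c1cc(OCc2ccccc2)c(OCc2ccccc2)c(OCc2ccccc2)c1 | intermediate
14 | 6-[(2R,3R)-5,7-bis(benzyloxy)-3-hydroxychroman-2-yl]-2,2-diphenyl-1,3-benzodioxol-4-yl 3,4,5-tris(benzyloxy)benzoate | O=C(Oc1cc([C@H]2Oc3cc(OCc4ccccc4)cc(OCc4ccccc4)c3C[C@H]2O)cc2OC(c3ccccc3)(c3ccccc3)Oc12)c1cc(OCc2ccccc2)c(OCc2ccccc2)c(OCc2ccccc2)c1 | intermediate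
15 | 6-[(2R,3R)-5,7-bis(benzyloxy)-8-bromo-3-hydroxychroman-2-yl]-2,2-diphenyl-1,3-benzodioxol-4-yl 3,4,5-tris(benzyloxy)benzoate | O=C(Oc1cc([C@H]2Oc3c(Br)c(OCc4ccccc4)cc(OCc4ccccc4)c3C[C@H]2O)cc2OC(c3ccccc3)(c3ccccc3)Oc12)c1cc(OCc2ccccc2)c(OCc2ccccc2)c(OCc2ccccc2)c1 | intermediate
16 | (2R,3R)-5,7-bis(benzyloxy)-8-bromo-2-{2,2-diphenyl-7-[3,4,5-tris(benzyloxy)benzoyloxy]-1,3-benzodioxol-5-yl}chroman-3-yl 3,4,5-tris(benzyloxy)benzoate | O=C(Oc1cc([C@H]2Oc3c(Br)c(OCc4ccccc4)cc(OCc4ccccc4)c3C[C@H]2OC(=O)c2cc(OCc3ccccc3)c(OCc3ccccc3)c(OCc3ccccc3)c2)cc2OC(c3ccccc3)(c3ccccc3)Oc12)c1cc(OCc2ccccc2)c(OCc2ccccc2)c(OCc2ccccc2)c1 | intermediate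
17 | (−)-epicatechin, (2R,3R) | C1c2c(O)cc(O)cc2O[C@H](c2ccc(O)c(O)c2)[C@@H]1O | starting material
18 | 5,7,3',4'-tetra-O-benzyl-(−)-epicatechin | C1c2c(OCc3ccccc3)cc(OCc3ccccc3)cc2O[C@H](c2ccc(OCc3ccccc3)c(OCc3ccccc3)c2)[C@@H]1O | intermediate
19 | 8-bromo-5,7,3',4'-tetra-O-benzyl-(−)-epicatechin | C1c2c(OCc3ccccc3)cc(OCc3ccccc3)c(Br)c2O[C@H](c2ccc(OCc3ccccc3)c(OCc3ccccc3)c2)[C@@H]1O | intermediate
20 | 8-bromo-5,7,3',4'-tetra-O-benzyl-4β-(2-ethoxyethoxy)-(−)-epicatechin (2,3-cis-3,4-trans) | CCOCCO[C@H]1c2c(OCc3ccccc3)cc(OCc3ccccc3)c(Br)c2O[C@H](c2ccc(OCc3ccccc3)c(OCc3ccccc3)c2)[C@@H]1O | intermediate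
21 | protected dimer: 8-bromo-tetra-O-benzyl-epicatechin-(4β→6)-[8-bromo-5,7-di-O-benzyl-4',5'-O-diphenylmethylene-epigallocatechin 3,3'-bis-O-(tri-O-benzylgalloyl) ester] | O=C(Oc1cc([C@H]2Oc3c(Br)c(OCc4ccccc4)c([C@H]4c5c(OCc6ccccc6)cc(OCc6ccccc6)c(Br)c5O[C@H](c5ccc(OCc6ccccc6)c(OCc6ccccc6)c5)[C@@H]4O)c(OCc4ccccc4)c3C[C@H]2OC(=O)c2cc(OCc3ccccc3)c(OCc3ccccc3)c(OCc3ccccc3)c2)cc2OC(c3ccccc3)(c3ccccc3)Oc12)c1cc(OCc2ccccc2)c(OCc2ccccc2)c(OCc2ccccc2)c1 | intermediate
22 | epicatechin-(4β→6)-epigallocatechin 3,3'-di-O-gallate (CNP0237700.1) | O=C(Oc1cc([C@H]2Oc3cc(O)c([C@H]4c5c(O)cc(O)cc5O[C@H](c5ccc(O)c(O)c5)[C@@H]4O)c(O)c3C[C@H]2OC(=O)c2cc(O)c(O)c(O)c2)cc(O)c1O)c1cc(O)c(O)c(O)c1 | target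

Total step count: 15. Longest linear sequence: 11 steps (steps 1, 2, 3, 4, 6, 7, 8, 9, 10, 14, 15).

Steps most likely to fail

Step 6 (Proposed new method). The oxidised ether may be intercepted by ring A of a second molecule (intermolecular Friedel–Crafts oligomerisation) before the enol silane is added, DDQ may abstract hydride from a benzyl ether CH2, or the silyloxycarbenium ion may lose its silyl group without closing the ring. The fallback uses known chemistry, sets out from aldehyde 4 (with phenol 6) and comes back at ketone 13, bypassing step 7 as well. Ethynylmagnesium bromide in THF at −78 °C adds to the aldehyde of 4 faster than to the aryl ester and should give the racemic propargylic alcohol F1. Mitsunobu etherification of F1 with 6 (PPh3, DIAD) gives the aryl propargyl ether F2. Oxidation of the terminal alkyne with Ph3PAuNTf2 (5 mol %) and 8-methylquinoline N-oxide in 1,2-dichloroethane generates an α-oxo gold carbene at the terminal carbon, which ring A traps at its ortho position; this is the established route from aryl propargyl ethers to chroman-3-ones and delivers 13. In this fallback C2–C3 and C4–C4a are made in separate steps.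

Step 8. Epimerisation at C2 may be slower than reduction, or the facial discrimination by the catalyst may be weak, so that the trans alcohol or material of low enantiomeric purity forms; the enol of 13 may also be oxidised by traces of air. The fallback sets out from 13 and comes back at 14. LiBH(s-Bu)3 in THF at −78 °C reduces the ketone from the face anti to the 2-aryl group (substrate control, the standard route to 2,3-cis flavan-3-ols) and should give the racemic cis alcohol, that is 14 together with its enantiomer, the (2S,3S)-alcohol F3. Preparative chromatography on a chiral stationary phase separates the two. F3 is re-oxidised with Dess–Martin periodinane to 13 and recycled.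

Step 14. Attack at the hindered, bromine-deactivated C6 of 16 may be slow enough for the C4 cation to attack C6 of a second molecule of 20 (self-condensation) or of the product (over-oligomerisation). The fallback removes every nucleophilic ring-A position from the electrophile; it sets out from 18 and comes back at target 22. NBS (2.2 equiv) brominates 18 at C6 and C8 to give 6,8-dibromo-5,7,3',4'-tetra-O-benzyl-(−)-epicatechin F4. DDQ and 2-ethoxyethanol convert it into the doubly capped 4β-(2-ethoxyethoxy) electrophile F5. TMSOTf-promoted coupling of F5 with one equivalent of 16 can then only occur at C6 of 16 and gives the tribromo protected dimer F6. Hydrogenolysis over Pd(OH)2/C removes the benzyl groups, the ketal and all three bromines to give 22.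

Further compounds
F1 | step 6 | 6-(1-hydroxyprop-2-yn-1-yl)-2,2-diphenyl-1,3-benzodioxol-4-yl 3,4,5-tris(benzyloxy)benzoate (racemic) | C#CC(O)c1cc(OC(=O)c2cc(OCc3ccccc3)c(OCc3ccccc3)c(OCc3ccccc3)c2)c2OC(c3ccccc3)(c3ccccc3)Oc2c1
F2 | step 6 | 6-{1-[3,5-bis(benzyloxy)phenoxy]prop-2-yn-1-yl}-2,2-diphenyl-1,3-benzodioxol-4-yl 3,4,5-tris(benzyloxy)benzoate (racemic) | C#CC(Oc1cc(OCc2ccccc2)cc(OCc2ccccc2)c1)c1cc(OC(=O)c2cc(OCc3ccccc3)c(OCc3ccccc3)c(OCc3ccccc3)c2)c2OC(c3ccccc3)(c3ccccc3)Oc2c1
F3 | step 8 | 6-[(2S,3S)-5,7-bis(benzyloxy)-3-hydroxychroman-2-yl]-2,2-diphenyl-1,3-benzodioxol-4-yl 3,4,5-tris(benzyloxy)benzoate (enantiomer of 14) | O=C(Oc1cc([C@@H]2Oc3cc(OCc4ccccc4)cc(OCc4ccccc4)c3C[C@@H]2O)cc2OC(c3ccccc3)(c3ccccc3)Oc12)c1cc(OCc2ccccc2)c(OCc2ccccc2)c(OCc2ccccc2)c1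
F4 | step 14 | 6,8-dibromo-5,7,3',4'-tetra-O-benzyl-(−)-epicatechin | C1c2c(OCc3ccccc3)c(Br)c(OCc3ccccc3)c(Br)c2O[C@H](c2ccc(OCc3ccccc3)c(OCc3ccccc3)c2)[C@@H]1O
F5 | step 14 | 6,8-dibromo-5,7,3',4'-tetra-O-benzyl-4β-(2-ethoxyethoxy)-(−)-epicatechin | CCOCCO[C@H]1c2c(OCc3ccccc3)c(Br)c(OCc3ccccc3)c(Br)c2O[C@H](c2ccc(OCc3ccccc3)c(OCc3ccccc3)c2)[C@@H]1O
F6 | step 14 | tribromo protected dimer (as 21 with an additional bromine at C6 of the epicatechin unit) | O=C(Oc1cc([C@H]2Oc3c(Br)c(OCc4ccccc4)c([C@H]4c5c(OCc6ccccc6)c(Br)c(OCc6ccccc6)c(Br)c5O[C@H](c5ccc(OCc6ccccc6)c(OCc6ccccc6)c5)[C@@H]4O)c(OCc4ccccc4)c3C[C@H]2OC(=O)c2cc(OCc3ccccc3)c(OCc3ccccc3)c(OCc3ccccc3)c2)cc2OC(c3ccccc3)(c3ccccc3)Oc12)c1cc(OCc2ccccc2)c(OCc2ccccc2)c(OCc2ccccc2)c1
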